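A second is long beside the isomer's step and short beside the substrate's: in Tuesday's flask, mono adduct and isomer of the product relax towards each other with a half-life of 0.320 s, far less than the 21 s the substrate needs by its first step alone.

| setting | Monday's | Tuesday's | Sunday's | Saturday's |
|---|---|---|---|---|
| substrate | 0.0010 M (fed, over 10 s) | 0.0010 M | 0.0010 M | 0.0010 M (fed, over 10 s) |
| reagent | 3.00 mM | 3.00 mM | 3.00 mM (fed, over 10 s) | 3.00 mM |
| temperature | 100 °C | 100 °C | 100 °C |  |
| time | 15 s | 15 s | 15 s | 15 s |
| remark | all else is in the flask from the start; the feed brings no volume worth counting | everything together at the start | all else is in the flask from the start; the feed brings no volume worth counting | the addition at 60 °C, then warmed to 100 °C; the feed brings no volume worth counting |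

    substrate + reagent → mono adduct (k1 = 11.2 L mol⁻¹ s⁻¹, Ea1 = 47.0 kJ mol⁻¹)
    reagent + mono adduct → double product (k2 = 33.0 L mol⁻¹ s⁻¹, Ea2 = 52.0 kJ mol⁻¹)
    reagent + double product → tris adduct (k3 = 27.0 L mol⁻¹ s⁻¹, Ea3 = 62.0 kJ mol⁻¹)
    reagent + tris adduct → tetra adduct (k4 = 25.5 L mol⁻¹ s⁻¹, Ea4 = 58.0 kJ mol⁻¹)
    mono adduct ⇌ isomer of the product (K5 = 0.36, k5 = 0.574 s⁻¹, Ea5 = 99.0 kJ mol⁻¹, ΔH5 = −26.0 kJ mol⁻¹)
    substrate + mono adduct → side product (k6 = 19.9 L mol⁻¹ s⁻¹, Ea6 = 46.0 kJ mol⁻¹)
    (constants at 100 °C)

- a species is counted by the substrate in it: one side product counts as two
- constants are those at 100 °C; use the activation energies and enthalpies for any other temperature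

- the flask with the highest amount of double product, in percent of the substrate charged ("all alike" if they lie within 1.5 percentage points) (Monday's / Tuesday's / Sunday's / Saturday's / all alike)
- final double product, as a percentage of the substrate charged, in Monday's
- final double product, as a percentage of the substrate charged, in Tuesday's
- final double product, as a percentage of the substrate charged, in Sunday's
- final double product, as a percentage of the substrate charged, in Saturday's

Substrate takes up reagent to give mono adduct, and mono adduct takes up more to give double product, which goes on to tris and tetra adduct. Meanwhile mono adduct slips into the isomer and back, and the isomer takes up no reagent. Call these two together the pool.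

Two chemists dispute how fast the pool passes on in Tuesday's flask. The first counts the isomer as forming too slowly to matter, and so lets the whole pool pass at the second step's constant times c(reagent), 0.0990 s⁻¹. The second says the isomer's step stays at balance, because its relaxation is far shorter than the 7.0 s mono adduct needs by the second step alone. Then the free part of the pool is one divided by one plus the equilibrium constant, 73.5%. The pool's pass rate, the free rate, is therefore 0.0728 s⁻¹, a pseudo-first-order constant.

Each chemist then reckons two first-order stages in a row, with c(reagent) held at its charge and the first stage at 0.0336 s⁻¹. By 15 s, the first has 20.2% of the substrate past the second step, and the second has 16.6%. I side with the second, but my number counts double product, tris adduct and tetra adduct together, so it isn't the forecast's quantity.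

The forecast stands on the second chemist's side, taking about 73.5% of the pool as mono adduct. It names Tuesday's, on the ground that “both reagents are present in full from t = 0, giving the longest effective reaction time”. Its double product is 6.3% for Monday's, 10% for Tuesday's, 6.1% for Sunday's and 3.5% for Saturday's.

The simulation gives Tuesday's the most, with 9.25%, against 5.88% for Monday's, 5.76% for Sunday's and 2.74% for Saturday's.

In Tuesday's flask at 15.0 s, mono adduct is 73.7% of the pool, the second chemist's share, and 13.6% stands past the second step, below her 16.6%. The first chemist has her region in Saturday's flask, still at its lower temperature at 10.0 s, where nearly all of the pool is mono adduct. The neighbour of Tuesday's with 0.0051 M of reagent has a free rate of 0.124 s⁻¹, and the same two stages, the first at 0.0571 s⁻¹, put 34.6% past the second step. That flask shows 29.0% there at 15.0 s, of which double product is 14.9%.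

All constants were drawn at random within sensible limits, and the outcome is calculated.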